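**Retrosynthetic overview**
1. The oxirane is formed last, by face-selective O-atom transfer to the electron-rich 3Z γ,δ-olefin of a macrocyclic 1E,3Z-dienone, as an epoxidase would do.
2. The 14-membered carbocycle is formed first. The terminal π-system of an acyclic C20 chain attacks its own C14 acylium ion and makes the C14–C1 bond, which copies the geranylgeranyl C1/C14 closure. Loss of H-1 gives the dienone at the final oxidation level.
3. The seco acid comes from a C8–C9 Evans syn aldol that sets C8. The imide is then reduced to CH2OH and the carbinol oxidised to the ketone.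
4. The dienyl imide partner comes from a pent-4-enoyl imide and a (Z)-iodo diene by B-alkyl Suzuki coupling, which fixes 3Z. The aldehyde partner comes from (R)-citronellal (C12) by organocatalytic α-benzoyloxylation (C13), oxidation and ozonolysis.

Assumption: the presumed biosynthesis is the cembrane one (C-1 of a geranylgeranyl chain is attacked by the terminal π bond, closing the ring at the carbon that carries the C3 unit, and olefin epoxidation follows), and cembrane numbering is used throughout: C1 = ring carbon with isopropyl, C2 = olefinic CH, C3/C4 = oxirane, C8 = CH(CH2OH) with CH2OH = C19, C9 and C14 = ketones, C12 = CHCH3, C13 = CHOH.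

**Step 1**
Reactants: 1 (R)-citronellal
Product: 3 (2S,3R)-2-(benzoyloxy)-3,7-dimethyloct-6-enoic acid, via α-benzoyloxy aldehyde 2 (not isolated)
Conditions: (BzO)2, (S)-2-tritylpyrrolidine (10 mol %), hydroquinone (10 mol %), THF, 0 °C to rt; then NaClO2, NaH2PO4, 2-methylbut-2-ene, t-BuOH/H2O, 0 °C
Reagents that add atoms: dibenzoyl peroxide O=C(OOC(=O)c1ccccc1)c1ccccc1; sodium chlorite [Na+].[O-]Cl=O
Why: In this enamine-catalysed α-benzoyloxylation the trityl group shields one enamine face, so the BzO group arrives under catalyst control to set 13S (C12 comes unchanged from citronellal), and the configurationally labile aldehyde is consumed at once by a Pinnick oxidation whose HOCl is trapped by 2-methylbut-2-ene so that the trisubstituted olefin survives.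

**Step 2**
Reactants: 3 (2S,3R)-2-(benzoyloxy)-3,7-dimethyloct-6-enoic acid
Product: 4 tert-butyl (2S,3R)-2-(benzoyloxy)-3,7-dimethyloct-6-enoate
Conditions: Cl3CC(=NH)Ot-Bu (2 equiv), CH2Cl2/cyclohexane, rt
Reagents that add atoms: tert-butyl 2,2,2-trichloroacetimidate CC(C)(C)OC(=N)C(Cl)(Cl)Cl
Why: Trichloroacetimidate esterification (self-catalysed tert-butyl transfer to the carboxylic acid) needs no base or strong acid, so the benzoate, the olefin and the α-stereocentre are untouched.

**Step 3**
Reactants: 4 tert-butyl (2S,3R)-2-(benzoyloxy)-3,7-dimethyloct-6-enoate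
Product: 6 tert-butyl (2S,3R)-2-(benzoyloxy)-3-methyl-6-oxohexanoate, via secondary ozonide 5 (not isolated)
Conditions: O3, CH2Cl2, −78 °C (Sudan III end point); then PPh3, −78 °C to rt
Reagents that add atoms: ozone [O-][O+]=O
Why: Criegee ozonolysis with reductive work-up cleaves the only C=C bond to the C9 aldehyde, while both esters and both stereocentres are inert.

**Step 4**
Reactants: 7 (R)-4-benzyl-1,3-oxazolidin-2-one; 8 pent-4-enoyl chloride
Product: 9 (R)-4-benzyl-3-(pent-4-enoyl)-1,3-oxazolidin-2-one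
Conditions: Et3N, DMAP (cat.), CH2Cl2, 0 °C to rt
Reagents that add atoms: none
Why: DMAP-catalysed N-acylation of the oxazolidinone by the acid chloride is fast and leaves the auxiliary stereocentre untouched.

**Step 5**
Reactants: 10 (E)-4-methylpent-2-enal; 11 ethyltriphenylphosphonium iodide
Product: 15 (2Z,4E)-2-iodo-6-methylhepta-2,4-diene, via ethylidene ylide 12 (not isolated), via iodophosphonium salt 13 (not isolated), via iodo ylide 14 (not isolated)
Conditions: n-BuLi, THF, rt; I2, −78 °C; NaHMDS, −20 °C; then 10, −78 to −20 °C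
Reagents that add atoms: iodine II
Why: In this Stork–Zhao-type Wittig olefination the non-stabilised α-iodo ylide reacts through the kinetic cis-oxaphosphetane and places iodine cis to the alkenyl residue (2Z), while the enal double bond stays E.

**Step 6**
Reactants: 9 (R)-4-benzyl-3-(pent-4-enoyl)-1,3-oxazolidin-2-one; 15 (2Z,4E)-2-iodo-6-methylhepta-2,4-diene
Product: 17 (R)-4-benzyl-3-[(6Z,8E)-6,10-dimethylundeca-6,8-dienoyl]-1,3-oxazolidin-2-one, via B-alkyl-9-BBN 16 (not isolated)
Conditions: 9-BBN-H, THF, rt; then 15, PdCl2(dppf) (5 mol %), AsPh3, Cs2CO3, DMF/H2O, rt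
Reagents that add atoms: none
Why: 9-BBN hydroborates the terminal olefin anti-Markovnikov much faster than it attacks the imide, and the B-alkyl Suzuki–Miyaura coupling proceeds with retention at the alkenyl iodide, so the trisubstituted olefin (later C3=C4) is fixed as Z.

**Step 7**
Reactants: 17 (R)-4-benzyl-3-[(6Z,8E)-6,10-dimethylundeca-6,8-dienoyl]-1,3-oxazolidin-2-one; 6 tert-butyl (2S,3R)-2-(benzoyloxy)-3-methyl-6-oxohexanoate
Product: 20 tert-butyl (2S,3R,6S,7R,11Z,13E)-2-(benzoyloxy)-7-[(4R)-4-benzyl-2-oxo-1,3-oxazolidine-3-carbonyl]-6-hydroxy-3,11,15-trimethylhexadeca-11,13-dienoate, via boron enolate 18 (not isolated), via boron aldolate 19 (not isolated)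
Conditions: n-Bu2BOTf, Et3N, CH2Cl2, 0 °C; 6, −78 to 0 °C; then pH 7 buffer, MeOH, 30 % H2O2, 0 °C
Reagents that add atoms: none
Why: In the Evans syn aldol the Z-boron enolate reacts through a Zimmerman–Traxler chair in which the (R)-benzyl auxiliary dictates the enolate face and sets C8 (chain C7, R here only because the imide carbon outranks C9 and S once it is CH2OH), while the C9 carbinol centre is removed later and the diene and esters are inert to the conditions.

**Step 8**
Reactants: 20 aldol adduct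
Product: 21 tert-butyl (2S,3R,6S,7S,11Z,13E)-2-(benzoyloxy)-6-hydroxy-7-(hydroxymethyl)-3,11,15-trimethylhexadeca-11,13-dienoate
Conditions: NaBH4, THF/H2O, 0 °C to rt
Reagents that add atoms: none
Why: Reductive auxiliary removal works because borohydride attacks only the activated exocyclic imide carbonyl, giving the C19 CH2OH without epimerising C8 and leaving the tert-butyl ester and the benzoate intact.

**Step 9**
Reactants: 21 diol
Product: 22 tert-butyl (2S,3R,6S,7S,11Z,13E)-2-(benzoyloxy)-7-{[(tert-butyldimethylsilyl)oxy]methyl}-6-hydroxy-3,11,15-trimethylhexadeca-11,13-dienoate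
Conditions: TBSCl (1.05 equiv), imidazole, CH2Cl2, 0 °C
Reagents that add atoms: tert-butyldimethylsilyl chloride CC(C)(C)[Si](C)(C)Cl
Why: Sterically controlled silylation takes the primary C19 hydroxyl far faster than the flanked secondary C9 hydroxyl.

**Step 10**
Reactants: 22 mono-TBS ether
Product: 23 tert-butyl (2S,3R,7S,11Z,13E)-2-(benzoyloxy)-7-{[(tert-butyldimethylsilyl)oxy]methyl}-3,11,15-trimethyl-6-oxohexadeca-11,13-dienoate
Conditions: Dess–Martin periodinane, CH2Cl2, 0 °C to rt
Reagents that add atoms: none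
Why: Dess–Martin oxidation converts the only free carbinol into the C9 ketone under near-neutral conditions, so C8 is not enolised, the silyloxy group is not eliminated and the diene is untouched.

**Step 11**
Reactants: 23 keto tert-butyl ester
Product: 25 (2S,3R,7S,11Z,13E)-2-(benzoyloxy)-7-{[(tert-butyldimethylsilyl)oxy]methyl}-3,11,15-trimethyl-6-oxohexadeca-11,13-dienoic acid, via trimethylsilyl ester 24 (not isolated)
Conditions: TMSOTf, 2,6-lutidine, CH2Cl2, 0 °C; then pH 5 aq. buffer
Reagents that add atoms: none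
Why: In this silyl-triflate-mediated tert-butyl ester cleavage, O-silylation triggers E1 loss of isobutene and the silyl ester hydrolyses on work-up, and the buffered non-protic medium spares the primary TBS ether, the benzoate, the diene and the C8 centre.

**Step 12**
Reactants: 25 seco acid
Product: 28 (1E,3Z,8S,12R,13S)-13-(benzoyloxy)-19-[(tert-butyldimethylsilyl)oxy]cembra-1,3-diene-9,14-dione, via acid chloride 26 (not isolated), via chloro ketone 27 (not isolated)
Conditions: 1-chloro-N,N,2-trimethylpropenylamine, CH2Cl2, 0 °C; syringe pump into SnCl4 (5 equiv), CH2Cl2 (final 1 mM), −78 °C; then Et3N, −78 to 0 °C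
Reagents that add atoms: none
Why: Proposed new method: SnCl4 turns the acid chloride into an acylium-type complex (CO loss is held back by the electron-poor α-benzoyloxy group and the C9 ketone is masked in situ as its SnCl4 complex), the diene terminus C1 attacks it in a 14-membered cation–olefin closure because only this attack gives the secondary/tertiary allyl cation C2–C4, ion-pair chloride capture at C2 at −78 °C is faster than rotation about C3–C4 so 3Z is kept, and Et3N then removes the doubly activated H-1 (E1cB) to give the more stable 1E dienone without touching C8, C12 or C13; the closest known reactions are the SnCl4-induced closure of geranylgeranoyl chloride to a 14-membered β-chloro ketone and the Darzens–Nenitzescu (Kondakov) acylation of olefins followed by dehydrochlorination.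

**Step 13**
Reactants: 28 protected macrocyclic dienone
Product: 30 (1E,3Z,8S,12R,13S)-13,19-dihydroxycembra-1,3-diene-9,14-dione, via silyl ether ketol 29 (not isolated)
Conditions: K2CO3 (0.2 equiv), MeOH, 0 °C; AcOH quench, evaporate; then HF·pyridine, THF, 0 °C
Reagents that add atoms: none
Why: Zemplén-type transesterification removes the activated α-keto benzoate within minutes at 0 °C, faster than enolisation at C8 or C13 or β-elimination of the silyloxy group, and fluoride-driven desilylation then frees C19-OH under non-basic conditions that cannot trigger retro-aldol loss of formaldehyde.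

**Step 14**
Reactants: 30 macrocyclic dienone diol
Product: 31 (1E,3S,4R,8S,12R,13S)-3,4-epoxy-13,19-dihydroxycembr-1-ene-9,14-dione (target CNP0110598.2)
Conditions: ent-Shi ketone (L-fructose series, 30 mol %), Oxone, K2CO3, Bu4NHSO4, MeCN–DMM/aq. Na2B4O7–Na2EDTA, 0 °C
Reagents that add atoms: potassium peroxymonosulfate (Oxone) [K+].[O-]S(=O)(=O)OO
Why: In the Shi asymmetric epoxidation the electrophilic dioxirane selects the electron-rich trisubstituted γ,δ-olefin over the enone C=C, the spiro transition state of the L-series ketone (olefinic H in the crowded quadrant) delivers oxygen to the face that gives 3S,4R, and the concerted syn transfer turns the 3Z olefin into the cis-oxirane.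

**Compound list**
1 | (R)-citronellal, (3R)-3,7-dimethyloct-6-enal | CC(C)=CCC[C@@H](C)CC=O | starting material
2 | (2S,3R)-2-(benzoyloxy)-3,7-dimethyloct-6-enal | CC(C)=CCC[C@@H](C)[C@H](OC(=O)c1ccccc1)C=O | intermediate
3 | (2S,3R)-2-(benzoyloxy)-3,7-dimethyloct-6-enoic acid | CC(C)=CCC[C@@H](C)[C@H](OC(=O)c1ccccc1)C(=O)O | intermediate
4 | tert-butyl (2S,3R)-2-(benzoyloxy)-3,7-dimethyloct-6-enoate | CC(C)=CCC[C@@H](C)[C@H](OC(=O)c1ccccc1)C(=O)OC(C)(C)C | intermediate
5 | tert-butyl (2S,3R)-2-(benzoyloxy)-5-(5,5-dimethyl-1,2,4-trioxolan-3-yl)-3-methylpentanoate (secondary ozonide) | CC1(C)OOC(CC[C@@H](C)[C@H](OC(=O)c2ccccc2)C(=O)OC(C)(C)C)O1 | intermediate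
6 | tert-butyl (2S,3R)-2-(benzoyloxy)-3-methyl-6-oxohexanoate | O=CCC[C@@H](C)[C@H](OC(=O)c1ccccc1)C(=O)OC(C)(C)C | intermediate
7 | (R)-4-benzyl-1,3-oxazolidin-2-one | O=C1N[C@H](Cc2ccccc2)CO1 | starting material
8 | pent-4-enoyl chloride | C=CCCC(=O)Cl | starting material
9 | (R)-4-benzyl-3-(pent-4-enoyl)-1,3-oxazolidin-2-one | C=CCCC(=O)N1[C@H](Cc2ccccc2)COC1=O | intermediate
10 | (E)-4-methylpent-2-enal | CC(C)/C=C/C=O | starting material
11 | ethyltriphenylphosphonium iodide | CC[P+](c1ccccc1)(c1ccccc1)c1ccccc1.[I-] | starting material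
12 | ethylidenetriphenylphosphorane | CC=P(c1ccccc1)(c1ccccc1)c1ccccc1 | intermediate
13 | (1-iodoethyl)triphenylphosphonium iodide | CC(I)[P+](c1ccccc1)(c1ccccc1)c1ccccc1.[I-] | intermediate
14 | (1-iodoethylidene)triphenylphosphorane | CC(I)=P(c1ccccc1)(c1ccccc1)c1ccccc1 | intermediate
15 | (2Z,4E)-2-iodo-6-methylhepta-2,4-diene | CC(C)/C=C/C=C(/C)I | intermediate
16 | (R)-4-benzyl-3-[5-(9-borabicyclo[3.3.1]nonan-9-yl)pentanoyl]-1,3-oxazolidin-2-one | O=C(CCCCB1C2CCCC1CCC2)N1[C@H](Cc2ccccc2)COC1=O | intermediate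
17 | (R)-4-benzyl-3-[(6Z,8E)-6,10-dimethylundeca-6,8-dienoyl]-1,3-oxazolidin-2-one | CC(C)/C=C/C=C(/C)CCCCC(=O)N1[C@H](Cc2ccccc2)COC1=O | intermediate
18 | (Z)-dibutylboron enolate of 17 | CC(C)/C=C/C=C(/C)CCC/C=C(\OB(CCCC)CCCC)N1[C@H](Cc2ccccc2)COC1=O | intermediate
19 | O-dibutylboryl aldolate of 20 | CC(C)/C=C/C=C(/C)CCC[C@@H](C(=O)N1[C@H](Cc2ccccc2)COC1=O)[C@@H](OB(CCCC)CCCC)CC[C@@H](C)[C@H](OC(=O)c1ccccc1)C(=O)OC(C)(C)C | intermediate
20 | tert-butyl (2S,3R,6S,7R,11Z,13E)-2-(benzoyloxy)-7-[(4R)-4-benzyl-2-oxo-1,3-oxazolidine-3-carbonyl]-6-hydroxy-3,11,15-trimethylhexadeca-11,13-dienoate | CC(C)/C=C/C=C(/C)CCC[C@@H](C(=O)N1[C@H](Cc2ccccc2)COC1=O)[C@@H](O)CC[C@@H](C)[C@H](OC(=O)c1ccccc1)C(=O)OC(C)(C)C | intermediate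
21 | tert-butyl (2S,3R,6S,7S,11Z,13E)-2-(benzoyloxy)-6-hydroxy-7-(hydroxymethyl)-3,11,15-trimethylhexadeca-11,13-dienoate | CC(C)/C=C/C=C(/C)CCC[C@@H](CO)[C@@H](O)CC[C@@H](C)[C@H](OC(=O)c1ccccc1)C(=O)OC(C)(C)C | intermediate
22 | tert-butyl (2S,3R,6S,7S,11Z,13E)-2-(benzoyloxy)-7-{[(tert-butyldimethylsilyl)oxy]methyl}-6-hydroxy-3,11,15-trimethylhexadeca-11,13-dienoate | CC(C)/C=C/C=C(/C)CCC[C@@H](CO[Si](C)(C)C(C)(C)C)[C@@H](O)CC[C@@H](C)[C@H](OC(=O)c1ccccc1)C(=O)OC(C)(C)C | intermediate
23 | tert-butyl (2S,3R,7S,11Z,13E)-2-(benzoyloxy)-7-{[(tert-butyldimethylsilyl)oxy]methyl}-3,11,15-trimethyl-6-oxohexadeca-11,13-dienoate | CC(C)/C=C/C=C(/C)CCC[C@@H](CO[Si](C)(C)C(C)(C)C)C(=O)CC[C@@H](C)[C@H](OC(=O)c1ccccc1)C(=O)OC(C)(C)C | intermediate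
24 | trimethylsilyl ester of 25 | CC(C)/C=C/C=C(/C)CCC[C@@H](CO[Si](C)(C)C(C)(C)C)C(=O)CC[C@@H](C)[C@H](OC(=O)c1ccccc1)C(=O)O[Si](C)(C)C | intermediate
25 | (2S,3R,7S,11Z,13E)-2-(benzoyloxy)-7-{[(tert-butyldimethylsilyl)oxy]methyl}-3,11,15-trimethyl-6-oxohexadeca-11,13-dienoic acid (seco acid) | CC(C)/C=C/C=C(/C)CCC[C@@H](CO[Si](C)(C)C(C)(C)C)C(=O)CC[C@@H](C)[C@H](OC(=O)c1ccccc1)C(=O)O | intermediate
26 | acid chloride of 25 | CC(C)/C=C/C=C(/C)CCC[C@@H](CO[Si](C)(C)C(C)(C)C)C(=O)CC[C@@H](C)[C@H](OC(=O)c1ccccc1)C(=O)Cl | intermediate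
27 | (3Z,8S,12R,13S)-13-(benzoyloxy)-19-[(tert-butyldimethylsilyl)oxy]-2-chlorocembr-3-ene-9,14-dione (14-membered ring, mixture at C1 and C2) | CC(C)C1C(Cl)/C=C(/C)CCC[C@@H](CO[Si](C)(C)C(C)(C)C)C(=O)CC[C@@H](C)[C@H](OC(=O)c2ccccc2)C1=O | intermediate
28 | (1E,3Z,8S,12R,13S)-13-(benzoyloxy)-19-[(tert-butyldimethylsilyl)oxy]cembra-1,3-diene-9,14-dione | CC(C)/C1=C\C=C(\C)CCC[C@@H](CO[Si](C)(C)C(C)(C)C)C(=O)CC[C@@H](C)[C@H](OC(=O)c2ccccc2)C1=O | intermediate
29 | (1E,3Z,8S,12R,13S)-19-[(tert-butyldimethylsilyl)oxy]-13-hydroxycembra-1,3-diene-9,14-dione | CC(C)/C1=C\C=C(\C)CCC[C@@H](CO[Si](C)(C)C(C)(C)C)C(=O)CC[C@@H](C)[C@H](O)C1=O | intermediate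
30 | (1E,3Z,8S,12R,13S)-13,19-dihydroxycembra-1,3-diene-9,14-dione | CC(C)/C1=C\C=C(\C)CCC[C@@H](CO)C(=O)CC[C@@H](C)[C@H](O)C1=O | intermediate
31 | (1E,3S,4R,8S,12R,13S)-3,4-epoxy-13,19-dihydroxycembr-1-ene-9,14-dione (CNP0110598.2) | CC(C)/C1=C\[C@@H]2O[C@]2(C)CCC[C@@H](CO)C(=O)CC[C@@H](C)[C@H](O)C1=O | target

Total step count: 14. Longest linear sequence: 11 (steps 1, 2, 3, 7, 8, 9, 10, 11, 12, 13, 14).

**Three steps most likely to fail**

Step 12 (acylium–diene ring closure). It can fail in several ways: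
- CO loss or benzoate participation at the acylium stage.
- Oligomerisation instead of ring closure.
- Proton loss towards the C4 methyl group.
- Leakage of 3Z to 3E.

The fallback lowers the electrophile to the aldehyde level, so the same C14–C1 bond is made by a Prins-type closure instead of an acylation. It sets out from acid chloride 26. LiAlH(Ot-Bu)3 (THF, −78 °C) reduces 26 to the seco aldehyde (2S,3R,7S,11Z,13E)-2-(benzoyloxy)-7-{[(tert-butyldimethylsilyl)oxy]methyl}-3,11,15-trimethyl-6-oxohexadeca-11,13-dienal F1. SnCl4 (CH2Cl2, 1 mM, −78 °C) then lets the diene terminus attack the activated aldehyde, with chloride capture, to give the chlorohydrin (3Z,8S,12R,13S)-13-(benzoyloxy)-19-[(tert-butyldimethylsilyl)oxy]-2-chloro-14-hydroxycembr-3-en-9-one F2. Dess–Martin oxidation of the new carbinol brings the fallback back to the route at chloro ketone 27, which Et3N converts into 28 as before.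

Step 14 (facial selectivity of the epoxidation). The conformational bias of the macrocycle may override the catalyst and give the other cis-oxirane. The fallback delivers the oxygen anti to the electrophile instead of with it, so it inverts whatever facial bias direct O-transfer shows. It sets out from 30. NBS in THF/H2O at 0 °C forms the bromonium ion on the exposed face, and water opens it at the tertiary C4 to give the bromohydrin (1E,3R,4R,8S,12R,13S)-3-bromo-4,13,19-trihydroxycembr-1-ene-9,14-dione F3. Brief treatment with K2CO3 in MeOH at 0 °C closes the C4 alkoxide onto C3 with inversion, and the fallback comes back to the route at 31.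

Step 5 (α-iodo Wittig olefination of an enal). Yields are modest and the Z:E ratio can erode, and this geometry later becomes the cis-oxirane. The fallback builds the halo-olefin by stereoselective cross-coupling instead of olefination. It sets out from 10. CBr4/PPh3 (CH2Cl2, 0 °C) gives (E)-1,1-dibromo-5-methylhexa-1,3-diene F4. Trans-selective Pd-catalysed Negishi monomethylation (MeZnCl, PdCl2(DPEphos), THF, 0 °C) replaces only the bromine trans to the alkenyl chain and gives (2Z,4E)-2-bromo-6-methylhepta-2,4-diene F5. This bromide is coupled with borane 16 under the Suzuki conditions of step 6 at 50 °C, and the fallback comes back to the route at 17.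

**Further compounds**
F1 | step 12 | seco aldehyde (2S,3R,7S,11Z,13E)-2-(benzoyloxy)-7-{[(tert-butyldimethylsilyl)oxy]methyl}-3,11,15-trimethyl-6-oxohexadeca-11,13-dienal | CC(C)/C=C/C=C(/C)CCC[C@@H](CO[Si](C)(C)C(C)(C)C)C(=O)CC[C@@H](C)[C@H](OC(=O)c1ccccc1)C=O
F2 | step 12 | chlorohydrin (3Z,8S,12R,13S)-13-(benzoyloxy)-19-[(tert-butyldimethylsilyl)oxy]-2-chloro-14-hydroxycembr-3-en-9-one | CC(C)C1C(Cl)/C=C(/C)CCC[C@@H](CO[Si](C)(C)C(C)(C)C)C(=O)CC[C@@H](C)[C@H](OC(=O)c2ccccc2)C1O
F3 | step 14 | bromohydrin (1E,3R,4R,8S,12R,13S)-3-bromo-4,13,19-trihydroxycembr-1-ene-9,14-dione | CC(C)/C1=C\[C@@H](Br)[C@@](O)(C)CCC[C@@H](CO)C(=O)CC[C@@H](C)[C@H](O)C1=O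
F4 | step 5 | (E)-1,1-dibromo-5-methylhexa-1,3-diene | CC(C)/C=C/C=C(Br)Br
F5 | step 5 | (2Z,4E)-2-bromo-6-methylhepta-2,4-diene | CC(C)/C=C/C=C(/C)Br
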